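**Retrosynthetic overview**
1. Target ⇐ last-step unmasking (C14 dimethyl acetal, C15 silyl ether) of the fully acylated bicyclic lactone.
2. Both rings in one operation: Ni/Cr-mediated alkenylation of a seco iodo-aldehyde forms C5–C6 and closes the ten-membered carbocycle; the C6 alkoxide so formed then closes the α-methylene-γ-lactone onto the C12 methyl ester (carbocycle first, lactone immediately after, same flask).
3. Seco aldehyde ⇐ indium Barbier union at C7–C8 (sets C7 and C8) of a C9-acyloxy aldehyde with a 2-(bromomethyl)enoate, then C8 angeloylation, Si→I exchange and C6 oxidation.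
4. C9-acyloxy aldehyde ⇐ Stille coupling, Sharpless epoxidation, titanium-assisted epoxide opening by (R)-2-methylbutanoic acid (sets C9, installs the ester), glycol cleavage.
5. Alkenyl iodide chain ⇐ anti-carbomagnesiation of a silylated propargyl alcohol (C4=C5 geometry), cross-metathesis and α-iodination (C1=C10 geometry).

Locants C1–C15 are the germacranolide numbering of the target (C12 lactone carbonyl, C13 exocyclic methylene, C14 aldehyde carbon, C15 hydroxymethyl carbon).
Assumption: (R)-2-methylbutanoic acid, angelic acid, (E)-3-(tributylstannyl)prop-2-en-1-ol, 3-(trimethylsilyl)prop-2-yn-1-ol and 2-(tert-butyldimethylsilyloxy)acetaldehyde are bought as catalogue compounds.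

**Route**

Step 1
Reactants: 1 3-(trimethylsilyl)prop-2-yn-1-ol; 2 but-3-en-1-ylmagnesium bromide
Product: 4 (E)-2-(but-3-en-1-yl)-3-(trimethylsilyl)prop-2-en-1-ol, via alkenylmagnesium alkoxide 3 (not isolated)
Conditions: 2 (3 equiv), CuI (10 mol %), THF, 0 °C to 65 °C; then H2O
Reagents that add atoms: none
Why: Copper-catalysed anti-carbomagnesiation of a propargylic alcohol: the magnesium alkoxide directs the butenyl group to the carbinol-side alkyne carbon and holds the new C–Mg bond cis to CH2O, so protonation leaves SiMe3 cis to the butenyl chain and fixes the C4=C5 geometry.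

Step 2
Reactants: 4 (E)-2-(but-3-en-1-yl)-3-(trimethylsilyl)prop-2-en-1-ol
Product: 5 tert-butyldiphenylsilyl ether of 4
Conditions: TBDPSCl, imidazole, CH2Cl2, 0 °C to rt
Reagents that add atoms: tert-butyl(chloro)diphenylsilane, CC(C)(C)[Si](Cl)(c1ccccc1)c1ccccc1
Why: Standard silylation of a primary allylic alcohol; the bulky silyl ether masks C15–OH until the last step.

Step 3
Reactants: 5 tert-butyldiphenylsilyl ether of 4; 6 (E)-but-2-enal
Product: 7 (2E,6E)-6-[(tert-butyldiphenylsilyloxy)methyl]-7-(trimethylsilyl)hepta-2,6-dienal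
Conditions: 6 (5 equiv), second-generation Hoveyda–Grubbs catalyst (5 mol %), CH2Cl2, 40 °C
Reagents that add atoms: none
Why: Olefin cross-metathesis of a terminal alkene with excess crotonaldehyde gives the (E)-enal under thermodynamic control, while the trisubstituted alkenylsilane is too hindered to react.

Step 4
Reactants: 7 (2E,6E)-6-[(tert-butyldiphenylsilyloxy)methyl]-7-(trimethylsilyl)hepta-2,6-dienal
Product: 8 (2Z,6E)-2-iodo-6-[(tert-butyldiphenylsilyloxy)methyl]-7-(trimethylsilyl)hepta-2,6-dienal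
Conditions: I2, DMAP (20 mol %), K2CO3, THF/H2O 1:1, rt
Reagents that add atoms: iodine, II
Why: Amine-catalysed α-iodination of an enal (conjugate addition of DMAP, iodination, elimination) gives the (Z)-α-iodoenal, which places iodine cis to the chain as required for the C1=C10 geometry.

Step 5
Reactants: 8 (2Z,6E)-2-iodo-6-[(tert-butyldiphenylsilyloxy)methyl]-7-(trimethylsilyl)hepta-2,6-dienal
Product: 9 dimethyl acetal of 8
Conditions: HC(OMe)3, PPTS (cat.), MeOH, rt
Reagents that add atoms: trimethyl orthoformate, COC(OC)OC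
Why: Acid-catalysed acetalisation masks the C14 aldehyde so that later carbonyl additions occur only at the intended aldehydes.

Step 6
Reactants: 9 dimethyl acetal of 8; 10 (E)-3-(tributylstannyl)prop-2-en-1-ol
Product: 11 (2E,4E,8E)-4-(dimethoxymethyl)-8-[(tert-butyldiphenylsilyloxy)methyl]-9-(trimethylsilyl)nona-2,4,8-trien-1-ol
Conditions: Pd2(dba)3 (2.5 mol %), AsPh3, CuI, NMP, 45 °C
Reagents that add atoms: none
Why: Stille cross-coupling joins the hindered alkenyl iodide and the (E)-alkenylstannane with retention of both olefin geometries.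

Step 7
Reactants: 11 (2E,4E,8E)-4-(dimethoxymethyl)-8-[(tert-butyldiphenylsilyloxy)methyl]-9-(trimethylsilyl)nona-2,4,8-trien-1-ol
Product: 12 (2S,3S)-2,3-epoxy alcohol of 11
Conditions: Ti(OiPr)4 (10 mol %), L-(+)-diethyl tartrate (12 mol %), t-BuOOH, 4 Å molecular sieves, CH2Cl2, −20 °C
Reagents that add atoms: tert-butyl hydroperoxide, CC(C)(C)OO
Why: Sharpless asymmetric epoxidation: only the alkene of the free allylic alcohol reacts, and L-(+)-tartrate delivers oxygen to the face that gives the (2S,3S)-epoxy alcohol.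

Step 8
Reactants: 12 (2S,3S)-2,3-epoxy alcohol of 11; 13 (R)-2-methylbutanoic acid
Product: 14 (2S,3R)-1,2-diol 3-[(R)-2-methylbutanoate]
Conditions: 13 (1.5 equiv), Ti(OiPr)4 (1.5 equiv), CH2Cl2, rt
Reagents that add atoms: none
Why: Sharpless titanium-assisted opening of a 2,3-epoxy alcohol: the titanium-bound carboxylate attacks the allylic C3 position with inversion, which sets the C9 stereocentre (R) and installs the 2-methylbutanoate in the same event.

Step 9
Reactants: 14 (2S,3R)-1,2-diol 3-[(R)-2-methylbutanoate]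
Product: 15 (R)-2-acyloxy aldehyde (C8 aldehyde; C9 ester)
Conditions: NaIO4, THF/pH 7 buffer, 0 °C; used crude
Reagents that add atoms: none
Why: Periodate (Malaprade) cleavage of the terminal 1,2-diol unveils the C8 aldehyde under neutral conditions without touching the ester-bearing stereocentre.

Step 10
Reactants: 16 2-(tert-butyldimethylsilyloxy)acetaldehyde; 17 methyl acrylate
Product: 18 methyl 4-(tert-butyldimethylsilyloxy)-3-hydroxy-2-methylidenebutanoate (racemic)
Conditions: DABCO (0.5 equiv), neat, rt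
Reagents that add atoms: none
Why: Morita–Baylis–Hillman reaction of an unhindered aldehyde with methyl acrylate; the carbinol centre is formed as a racemate and is erased in the next step.

Step 11
Reactants: 18 methyl 4-(tert-butyldimethylsilyloxy)-3-hydroxy-2-methylidenebutanoate
Product: 19 methyl (Z)-2-(bromomethyl)-4-(tert-butyldimethylsilyloxy)but-2-enoate
Conditions: NBS, Me2S, CH2Cl2, 0 °C to rt
Reagents that add atoms: N-bromosuccinimide, O=C1CCC(=O)N1Br
Why: Corey–Kim-type bromination of a Morita–Baylis–Hillman alcohol proceeds with allylic transposition to the thermodynamically favoured (Z)-2-(bromomethyl)enoate.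

Step 12
Reactants: 15 (R)-2-acyloxy aldehyde; 19 methyl (Z)-2-(bromomethyl)-4-(tert-butyldimethylsilyloxy)but-2-enoate
Product: 20 C7–C8 adduct (7S,8S,9R; free C8–OH; C6 as CH2OTBS; methyl 2-methylidene ester)
Conditions: In powder (1.5 equiv), 19 (1.5 equiv), DMF, rt
Reagents that add atoms: none
Why: Indium-mediated Barbier allylation: γ-attack of the (Z)-allyl unit through a chair-like six-membered transition state gives the syn C7/C8 relationship, and Felkin–Anh (polar) approach anti to the C9 acyloxy group gives the anti C8/C9 relationship, so C7 and C8 are set together.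

Step 13
Reactants: 20 C7–C8 adduct; 21 angelic acid [(Z)-2-methylbut-2-enoic acid]
Product: 22 C8 angelate of 20
Conditions: 21, 2,4,6-Cl3C6H2COCl, Et3N, toluene, rt; then 20, 75 °C
Reagents that add atoms: none
Why: Yamaguchi mixed-anhydride esterification run without DMAP acylates the hindered C8 alcohol while keeping the (Z) geometry of the angelate.

Step 14
Reactants: 22 C8 angelate of 20
Product: 23 C5 alkenyl iodide (SiMe3 replaced by I)
Conditions: NIS, MeCN/ClCH2CN 4:1, 0 °C
Reagents that add atoms: N-iodosuccinimide, O=C1CCC(=O)N1I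
Why: Ipso-iododesilylation of the alkenylsilane (β-silyl cation pathway) occurs with retention in nitrile solvent, and the electron-poor or deactivated alkenes elsewhere do not compete.

Step 15
Reactants: 23 C5 alkenyl iodide
Product: 24 C6 primary alcohol
Conditions: HF·pyridine, pyridine, THF, 0 °C; taken on at once
Reagents that add atoms: none
Why: Buffered HF·pyridine removes the primary TBS ether selectively in the presence of the TBDPS ether and the acetal.

Step 16
Reactants: 24 C6 primary alcohol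
Product: 25 seco iodo-aldehyde (C6 aldehyde)
Conditions: Dess–Martin periodinane, NaHCO3, CH2Cl2, 0 °C; used crude
Reagents that add atoms: none
Why: Buffered Dess–Martin oxidation gives the aldehyde under non-basic conditions so that the C7 stereocentre next to it is not epimerised.

Step 17
Reactants: 25 seco iodo-aldehyde
Product: 27 protected bicyclic lactone (C14 dimethyl acetal; C15 OTBDPS), via macrocyclic hydroxy ester 26 (not isolated)
Conditions: CrCl2 (10 equiv), NiCl2 (2 mol %), DMSO/THF, 2 mM by slow addition, rt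
Reagents that add atoms: none
Why: Nozaki–Hiyama–Kishi alkenylation run as a macrocyclisation: the alkenyl iodide is metallated with retention of geometry and adds to the C6 aldehyde anti to the branched C8 substituent (Felkin–Anh, which is also the anti C5–C6–C7–C8 torsion a trans-fused ring needs), setting C6 (R), and the alkoxide of 26 then acylates itself with the neighbouring methyl ester to close the trans-fused α-methylene-γ-lactone in the same operation.

Step 18
Reactants: 27 protected bicyclic lactone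
Product: 29 target CNP0290361.1, via silyl-protected enal 28 (not isolated)
Conditions: 48 % aq. HF, MeCN, 0 °C to rt
Reagents that add atoms: water, O
Why: Aqueous HF hydrolyses the dimethyl acetal to the conjugated aldehyde and cleaves the silyl ether by Si–F bond formation, with no stereocentre or olefin geometry affected.

**Compound list**
1 | 3-(trimethylsilyl)prop-2-yn-1-ol | C[Si](C)(C)C#CCO | starting material
2 | but-3-en-1-ylmagnesium bromide | C=CCC[Mg]Br | starting material
3 | alkenylmagnesium alkoxide from 1 and 2 (C–Mg cis to the CH2OMgBr arm) | C[Si](C)(C)/C([Mg]Br)=C(/CO[Mg]Br)CCC=C | intermediate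
4 | (E)-2-(but-3-en-1-yl)-3-(trimethylsilyl)prop-2-en-1-ol (SiMe3 cis to the butenyl chain) | C[Si](C)(C)/C=C(/CO)CCC=C | intermediate
5 | tert-butyldiphenylsilyl ether of 4 | C[Si](C)(C)/C=C(/CO[Si](c1ccccc1)(c1ccccc1)C(C)(C)C)CCC=C | intermediate
6 | (E)-but-2-enal (crotonaldehyde) | C/C=C/C=O | starting material
7 | (2E,6E)-6-[(tert-butyldiphenylsilyloxy)methyl]-7-(trimethylsilyl)hepta-2,6-dienal | C[Si](C)(C)/C=C(/CO[Si](c1ccccc1)(c1ccccc1)C(C)(C)C)CC/C=C/C=O | intermediate
8 | (2Z,6E)-2-iodo-6-[(tert-butyldiphenylsilyloxy)methyl]-7-(trimethylsilyl)hepta-2,6-dienal | C[Si](C)(C)/C=C(/CO[Si](c1ccccc1)(c1ccccc1)C(C)(C)C)CC/C=C(/C=O)I | intermediate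
9 | dimethyl acetal of 8 | C[Si](C)(C)/C=C(/CO[Si](c1ccccc1)(c1ccccc1)C(C)(C)C)CC/C=C(/C(OC)OC)I | intermediate
10 | (E)-3-(tributylstannyl)prop-2-en-1-ol | CCCC[Sn](CCCC)(CCCC)/C=C/CO | starting material
11 | (2E,4E,8E)-4-(dimethoxymethyl)-8-[(tert-butyldiphenylsilyloxy)methyl]-9-(trimethylsilyl)nona-2,4,8-trien-1-ol | C[Si](C)(C)/C=C(/CO[Si](c1ccccc1)(c1ccccc1)C(C)(C)C)CC/C=C(/C(OC)OC)\C=C\CO | intermediate
12 | (2S,3S)-2,3-epoxy alcohol of 11 (oxirane carbons are the later C8 precursor and C9) | C[Si](C)(C)/C=C(/CO[Si](c1ccccc1)(c1ccccc1)C(C)(C)C)CC/C=C(/C(OC)OC)[C@@H]1O[C@H]1CO | intermediate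
13 | (R)-2-methylbutanoic acid | CC[C@@H](C)C(=O)O | starting material
14 | (2S,3R)-1,2-diol 3-[(R)-2-methylbutanoate] from opening of 12 at C3 (C9 ester, R) | C[Si](C)(C)/C=C(/CO[Si](c1ccccc1)(c1ccccc1)C(C)(C)C)CC/C=C(/C(OC)OC)[C@@H](OC(=O)[C@H](C)CC)[C@@H](O)CO | intermediate
15 | (2R,3E,7E)-3-(dimethoxymethyl)-1-oxo-7-[(tert-butyldiphenylsilyloxy)methyl]-8-(trimethylsilyl)octa-3,7-dien-2-yl (R)-2-methylbutanoate | C[Si](C)(C)/C=C(/CO[Si](c1ccccc1)(c1ccccc1)C(C)(C)C)CC/C=C(/C(OC)OC)[C@@H](OC(=O)[C@H](C)CC)C=O | intermediate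
16 | 2-(tert-butyldimethylsilyloxy)acetaldehyde | CC(C)(C)[Si](C)(C)OCC=O | starting material
17 | methyl acrylate | C=CC(=O)OC | starting material
18 | methyl 4-(tert-butyldimethylsilyloxy)-3-hydroxy-2-methylidenebutanoate (racemic) | C=C(C(=O)OC)C(O)CO[Si](C)(C)C(C)(C)C | intermediate
19 | methyl (Z)-2-(bromomethyl)-4-(tert-butyldimethylsilyloxy)but-2-enoate | COC(=O)/C(CBr)=C/CO[Si](C)(C)C(C)(C)C | intermediate
20 | methyl (3S,4S,5R,6E,10E)-3-[(tert-butyldimethylsilyloxy)methyl]-6-(dimethoxymethyl)-4-hydroxy-2-methylidene-5-[(R)-2-methylbutanoyloxy]-10-[(tert-butyldiphenylsilyloxy)methyl]-11-(trimethylsilyl)undeca-6,10-dienoate | C[Si](C)(C)/C=C(/CO[Si](c1ccccc1)(c1ccccc1)C(C)(C)C)CC/C=C(/C(OC)OC)[C@@H](OC(=O)[C@H](C)CC)[C@@H](O)[C@@H](C(=C)C(=O)OC)CO[Si](C)(C)C(C)(C)C | intermediate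
21 | angelic acid, (Z)-2-methylbut-2-enoic acid | C/C=C(/C)C(=O)O | starting material
22 | 4-O-angeloyl derivative of 20 (C8 angelate) | C[Si](C)(C)/C=C(/CO[Si](c1ccccc1)(c1ccccc1)C(C)(C)C)CC/C=C(/C(OC)OC)[C@@H](OC(=O)[C@H](C)CC)[C@@H](OC(=O)/C(C)=C\C)[C@@H](C(=C)C(=O)OC)CO[Si](C)(C)C(C)(C)C | intermediate
23 | 11-iodo analogue of 22 (C5 alkenyl iodide, I cis to the C3 chain) | I/C=C(/CO[Si](c1ccccc1)(c1ccccc1)C(C)(C)C)CC/C=C(/C(OC)OC)[C@@H](OC(=O)[C@H](C)CC)[C@@H](OC(=O)/C(C)=C\C)[C@@H](C(=C)C(=O)OC)CO[Si](C)(C)C(C)(C)C | intermediate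
24 | C6 primary alcohol from 23 (3-hydroxymethyl) | I/C=C(/CO[Si](c1ccccc1)(c1ccccc1)C(C)(C)C)CC/C=C(/C(OC)OC)[C@@H](OC(=O)[C@H](C)CC)[C@@H](OC(=O)/C(C)=C\C)[C@@H](C(=C)C(=O)OC)CO | intermediate
25 | seco iodo-aldehyde (3-formyl; C7 is labelled R here by priority change only) | I/C=C(/CO[Si](c1ccccc1)(c1ccccc1)C(C)(C)C)CC/C=C(/C(OC)OC)[C@@H](OC(=O)[C@H](C)CC)[C@@H](OC(=O)/C(C)=C\C)[C@@H](C(=C)C(=O)OC)C=O | intermediate
26 | ten-membered (Z,Z)-cyclodecadiene hydroxy ester: C6–OH, C7 bearing the methyl 2-propenoate-2-yl group (as its chromium alkoxide in the flask) | O[C@@H]1/C=C(/CO[Si](c2ccccc2)(c2ccccc2)C(C)(C)C)CC/C=C(/C(OC)OC)[C@@H](OC(=O)[C@H](C)CC)[C@@H](OC(=O)/C(C)=C\C)[C@H]1C(=C)C(=O)OC | intermediate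
27 | (6R,7S,8S,9R)-germacranolide with C14 dimethyl acetal and C15 OTBDPS, 8-angelate, 9-(R)-2-methylbutanoate | C=C1C(=O)O[C@@H]2/C=C(/CO[Si](c3ccccc3)(c3ccccc3)C(C)(C)C)CC/C=C(/C(OC)OC)[C@@H](OC(=O)[C@H](C)CC)[C@@H](OC(=O)/C(C)=C\C)[C@@H]12 | intermediate
28 | C15 tert-butyldiphenylsilyl ether of the target (C14 aldehyde free) | C=C1C(=O)O[C@@H]2/C=C(/CO[Si](c3ccccc3)(c3ccccc3)C(C)(C)C)CC/C=C(/C=O)[C@@H](OC(=O)[C@H](C)CC)[C@@H](OC(=O)/C(C)=C\C)[C@@H]12 | intermediate
29 | CNP0290361.1: (6R,7S,8S,9R)-8-angeloyloxy-15-hydroxy-9-[(R)-2-methylbutanoyloxy]-14-oxogermacra-1(10),4,11(13)-trien-12,6-olide, both ring olefins cis in the ring | C=C1C(=O)O[C@@H]2/C=C(/CO)CC/C=C(/C=O)[C@@H](OC(=O)[C@H](C)CC)[C@@H](OC(=O)/C(C)=C\C)[C@@H]12 | target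

**Count**
Total steps: 18. Longest linear sequence: 16 (steps 1–9 and 12–18; steps 10–11 are a two-step side branch).

**Three steps most likely to fail, each with a fallback**

Step 17 (two-ring closure). Aldehyde 25 carries a doubly activated proton at C7 (α to the aldehyde and allylic to the acrylate) and a β-acyloxy group, so it may isomerise or eliminate during the slow addition; the C6 facial selectivity is predicted, not precedented on this ring. Fallback: set out from 23 and carry the acrylate through ring closure in masked form. Me2NH in MeOH adds to the 2-substituted acrylate (the angelate does not react) to give the β-dimethylamino ester F1. HF·pyridine then gives the primary alcohol F2, and Dess–Martin periodinane gives the aldehyde F3, whose C7 proton is no longer allylic. The same CrCl2/NiCl2 ring closure and lactonisation give the α-(dimethylaminomethyl) lactone F4. MeI followed by NaHCO3 (Hofmann-type elimination) restores the exocyclic methylene and comes back to the route at 27.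

Step 12 (Barbier union). Three things must go right together: syn C7/C8, Felkin C8/C9, and no shift of the C9 acyl group onto the new C8 oxygen. Fallback: set out from 19 and convert the bromide with B2pin2, CuCl and LiOtBu into the allylboronate F5. Heating F5 with 15 in toluene (Sc(OTf)3 if needed) runs the allylation through a closed boron-centred chair without a metal alkoxide that could move the ester, and after work-up comes back to the route at 20.

Step 13 (angeloylation). The C8 alcohol is hindered, heating with base may close the unwanted 8,12-lactone, and angelate can isomerise to tiglate. Fallback: set out from 20 and esterify at 0 °C (DCC, DMAP) with 2-[bis(2,2,2-trifluoroethoxy)phosphoryl]propanoic acid to give the phosphonate ester F6. Still–Gennari olefination of F6 with acetaldehyde (KN(SiMe3)2, 18-crown-6, THF, −78 °C) builds the (Z)-2-methylbut-2-enoate on the substrate and comes back to the route at 22.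

**Further compounds**
F1 | step 17 | β-dimethylamino ester from 23 (acrylate masked as its Me2NH adduct, new centre unassigned) | I/C=C(/CO[Si](c1ccccc1)(c1ccccc1)C(C)(C)C)CC/C=C(/C(OC)OC)[C@@H](OC(=O)[C@H](C)CC)[C@@H](OC(=O)/C(C)=C\C)[C@@H](C(CN(C)C)C(=O)OC)CO[Si](C)(C)C(C)(C)C
F2 | step 17 | primary alcohol from F1 (C6–OH) | I/C=C(/CO[Si](c1ccccc1)(c1ccccc1)C(C)(C)C)CC/C=C(/C(OC)OC)[C@@H](OC(=O)[C@H](C)CC)[C@@H](OC(=O)/C(C)=C\C)[C@@H](C(CN(C)C)C(=O)OC)CO
F3 | step 17 | aldehyde from F2 (C6 formyl) | I/C=C(/CO[Si](c1ccccc1)(c1ccccc1)C(C)(C)C)CC/C=C(/C(OC)OC)[C@@H](OC(=O)[C@H](C)CC)[C@@H](OC(=O)/C(C)=C\C)[C@@H](C(CN(C)C)C(=O)OC)C=O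
F4 | step 17 | α-(dimethylaminomethyl) analogue of lactone 27 | CN(C)CC1C(=O)O[C@@H]2/C=C(/CO[Si](c3ccccc3)(c3ccccc3)C(C)(C)C)CC/C=C(/C(OC)OC)[C@@H](OC(=O)[C@H](C)CC)[C@@H](OC(=O)/C(C)=C\C)[C@@H]12
F5 | step 12 | methyl 4-(tert-butyldimethylsilyloxy)-2-[(4,4,5,5-tetramethyl-1,3,2-dioxaborolan-2-yl)methyl]but-2-enoate (boron-bearing CH2 cis to CH2OTBS) | COC(=O)/C(CB1OC(C)(C)C(C)(C)O1)=C/CO[Si](C)(C)C(C)(C)C
F6 | step 13 | C8 2-[bis(2,2,2-trifluoroethoxy)phosphoryl]propanoate of 20 | C[Si](C)(C)/C=C(/CO[Si](c1ccccc1)(c1ccccc1)C(C)(C)C)CC/C=C(/C(OC)OC)[C@@H](OC(=O)[C@H](C)CC)[C@@H](OC(=O)C(C)P(=O)(OCC(F)(F)F)OCC(F)(F)F)[C@@H](C(=C)C(=O)OC)CO[Si](C)(C)C(C)(C)C
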